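Remarks on the chemistry (assumptions)
- Locants are eudesmane locants: ring A = C1–C5 and C10, ring B = C5–C10, C14 = methyl on C10, C15 = methyl on C4, C11 = carbinol carbon on C7.
- (5E)-Geranylacetone and (2E)-2-methylbut-2-en-1-ol are taken as commercial, isomerically pure starting materials.
- Lithium alkoxides and enolates that are formed and trapped within one reaction are given with the conditions; every species that links two reactions in one flask is numbered.

## Structural features

The target is a eudesmane: a trans-fused decalin with an angular methyl on C10, a methyl on C4 and a 2-hydroxyprop-2-yl group on C7. Ring A carries four contiguous stereocentres: C3 (S, equatorial acyloxy), C4 (S, fully substituted, equatorial acetoxy and axial methyl syn to the C10 methyl), C5 (R, axial H) and C10 (R, quaternary). The C3 and C4 oxygens are trans-diequatorial, so a syn-dihydroxylation of a ring alkene cannot give them, and methyl addition to a C4 ketone from the open α-face would give the wrong C4 epimer. Ring B holds a C6=C7–C8=O enone whose α-carbon C7 bears a free tertiary alcohol (C11); this unit is prone to retro-aldol cleavage and dehydration, and C5–H becomes vinylogously acidic once the enone is in place. The C3 ester is (2S,3R)-2,3-dimethyloxirane-2-carboxylate, an acid- and nucleophile-sensitive epoxide with two further stereocentres. Three oxygen functions must be told apart: a secondary ester, a tertiary acetate and a free tertiary alcohol. The key step exploits the pattern C3(O)–C4(quaternary)–C5(H)–C10(quaternary, methyl) of ring A together with the C8 carbonyl carbon standing 1,3 to C10. This is the imprint of a head-to-tail epoxy-polyene cyclization that ends on a methyl ketone enol, and the carbons C1–C10, C14 and C15 map directly onto geranylacetone.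

## Logic of the disconnections

19 to 16: the C7–C11 bond and the C6=C7 double bond are removed together. Cutting here takes away the fragile hydroxy-enone and three carbons in one operation and leaves a plain ring ketone carrying a selenium group at C7. The forward step must enolize only toward C7 and eliminate only toward C6; C9 is neopentyl and C11 has no hydrogen, which secures both.

16 to 15: the C7–Se bond is cut. The gain is a ketone with no activating group. The forward step needs a base that enolizes the ketone but not the acetate or the epoxy ester.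

15 to 14, and 14 to 9 + 12: the two acyl–oxygen bonds at O4 and O3 are cut, the tertiary one first in the backward sense. This leads to a diol whose two hydroxyls differ in substitution, so the secondary one can be acylated selectively with the precious acid 12 and the tertiary one acetylated afterwards. The demand is that the epoxide of 12 survives both acylations, which excludes Lewis acids in those steps.

12 to 11 to 10: the carboxyl oxidation level is lowered and the two epoxide C–O bonds are cut. This reduces the side chain to a commercial allylic alcohol and puts both side-chain stereocentres under reagent control. The forward epoxidation must deliver oxygen to the face that gives the (2R,3R) alcohol.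

9 to 7 to 6: the C4–O bond is traced back to a C4–C bond (hydroxyl from formyl, formyl from hydroxymethyl). An oxygen on the initiating carbon of a cationic cyclization would turn that carbon into a planar oxocarbenium ion and erase its configuration, whereas a carbon substituent can be carried through and exchanged for oxygen with retention afterwards. The forward oxidative migration must be faster at the aldehyde than at the ring ketone, and the alcohol oxidation must take the primary hydroxyl only.

6 to 4 (key): the C4–C5 and C9–C10 bonds are cut and the C4–O bond of an epoxide is restored. Both rings open to an acyclic chain; C5 and C10 disappear as stereocentres and C3 and C4 become the two carbons of one epoxide. The forward step must open the epoxide at its fully substituted carbon, fold chair–chair and end on the enol ether carbon.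

4 to 3 to 2 to 1: the two O–Si bonds, the epoxide C–O bonds and the allylic C–O bond are removed in turn. The result is a commercial, achiral C13 ketone that already contains C1–C10, C14 and C15. The forward steps must oxidize only the E-methyl of the terminal alkene, epoxidize only the allylic alkene with high enantioselectivity, and form the less substituted enol ether.

## Other disconnections considered

Alternative 1: Robinson annulation (the first that comes to mind). The cut is C1–C10 and C4–C5; the forward key step joins a 4-silyloxy-2-methylcyclohexanone with ethyl vinyl ketone to the octalone A1. A1 holds only C10. C5, C4 and C3 would each need their own stereo-defining operation (dissolving-metal reduction, α-hydroxylation of the Δ3 enol ether, ketone reduction). The annulation partner must also be made enantiopure and must carry the C8 oxygen through strongly basic steps. The chosen plan sets all four ring-A centres in one event from one catalytic epoxidation and is shorter.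

Alternative 2: Diels–Alder construction of ring B. The cut is C5–C6 and C9–C10; the forward key step adds a 2-silyloxy-diene to the enone A2 to give the cis-fused enedione A3. A2 is a β,β-disubstituted enone and a poor dienophile, and the cycloaddition has to create the quaternary C10. A3 is cis-fused and must be epimerized at C5, which is activated by both carbonyl systems and prone to double-bond migration. The C4 ketone can reach the 4α-oxygen/4β-methyl carbinol only indirectly, because a methyl nucleophile should add from the α-face, away from the C10 methyl. The chosen plan forms the trans fusion directly and sets C4 stereospecifically.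

Alternative 3: transannular cyclization of a ten-membered ring. The cut is C5–C10 alone; the forward key step protonates the C1=C10 alkene of the 3-oxygenated germacrone A4, the C4=C5 alkene attacks C10, and water captures the C4 cation. This mirrors the likely biogenesis and would give the equatorial C4 oxygen. A4 has C3 as its only stereocentre and a flexible ring with several conformers, so facial control of the ring fusion would be weak. The C4 cation can also lose a proton in competition with capture. An enantioselective route to the E,E-cyclodecadienone is longer than the whole chosen route to 4.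

Key step: step 4

## Route

Step 1
Reactants: 1 (5E)-6,10-dimethylundeca-5,9-dien-2-one (geranylacetone)
Product: 2 (5E,9E)-11-hydroxy-6,10-dimethylundeca-5,9-dien-2-one
Conditions: SeO2 (10 mol%), t-BuOOH (2.5 equiv), salicylic acid (10 mol%), CH2Cl2, rt
Reagents that add atoms: tert-butyl hydroperoxide, CC(C)(C)OO (oxygen relayed through the catalytic SeO2)
Why: SeO2-catalysed allylic oxidation (ene reaction, then [2,3]-sigmatropic shift) should take the E-methyl group of the terminal gem-dimethyl alkene, the usual site for acyclic terpenoid termini; the internal alkene and the ketone α-positions are expected to react more slowly under catalytic conditions at room temperature.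

Step 2
Reactants: 2 (5E,9E)-11-hydroxy-6,10-dimethylundeca-5,9-dien-2-one
Product: 3 (5E)-8-[(2S,3S)-3-(hydroxymethyl)-3-methyloxiran-2-yl]-6-methyloct-5-en-2-one
Conditions: Ti(OiPr)4 (10 mol%), L-(+)-diethyl tartrate (12 mol%), t-BuOOH (2 equiv), 4 Å molecular sieves, CH2Cl2, −20 °C
Reagents that add atoms: tert-butyl hydroperoxide, CC(C)(C)OO
Why: Sharpless asymmetric epoxidation; only the alkene of the titanium-bound allylic alcohol is oxidized, and L-(+)-tartrate is the ligand that gives (2S,3S)-epoxy alcohols from E-allylic alcohols of this substitution pattern, which sets the future C3 and C4.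

Step 3
Reactants: 3 (5E)-8-[(2S,3S)-3-(hydroxymethyl)-3-methyloxiran-2-yl]-6-methyloct-5-en-2-one
Product: 4 triethyl{[(2S,3S)-2-methyl-3-{(3E)-3-methyl-7-[(triethylsilyl)oxy]octa-3,7-dien-1-yl}oxiran-2-yl]methoxy}silane
Conditions: LiN(iPr)2 (2.3 equiv), THF, −78 °C; Et3SiCl (2.6 equiv), Et3N, −78 → 0 °C
Reagents that add atoms: chlorotriethylsilane, CC[Si](Cl)(CC)CC
Why: Double O-silylation; the amide base removes the hydroxyl proton and, under kinetic control, a proton of the ketone CH3 group, and the silyl chloride traps alkoxide and enolate on oxygen, so the less substituted enol ether (the later C8=C9 terminator) is formed while the epoxide is untouched at low temperature.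

Step 4
Reactants: 4 triethyl{[(2S,3S)-2-methyl-3-{(3E)-3-methyl-7-[(triethylsilyl)oxy]octa-3,7-dien-1-yl}oxiran-2-yl]methoxy}silane
Product: 6 (4aR,5R,6S,8aR)-6-hydroxy-5-(hydroxymethyl)-5,8a-dimethyloctahydronaphthalen-2(1H)-one, via triethylsilyl ether 5 (not isolated)
Conditions: MeAlCl2 (2 equiv), CH2Cl2 (0.01 M), −94 °C; Et3N/MeOH quench; then 1 M HCl, THF, 0 °C
Reagents that add atoms: none
Why: MeAlCl2 binds the epoxide oxygen, the C4–O bond ionizes as the C5=C10 alkene attacks C4 from the side opposite the departing oxygen, and the developing C10 cation is taken by the terminal carbon C9 of the enol silyl ether, whose oxocarbenium ion loses the silyl group to leave the C8 ketone; the reaction type is the Lewis acid-promoted, epoxide-initiated cation–olefin bicyclization with enol silyl ether termination. Ring A closes 6-endo at the alkene (C4–C5 bond, charge at the tertiary C10) with inversion at C4, and ring B closes 6-endo (C9–C10 bond, charge at the oxygen-stabilized C8). C3 is carried over unchanged from the epoxide and its oxygen lies equatorial in the chair–chair fold (3S). C4 is fixed by the epoxide geometry through backside attack: the group trans to the chain (CH2OSiEt3) becomes equatorial and the cis methyl becomes axial (C15 syn to C14). C5 and C10 arise by anti addition across the E-alkene in the chair–chair transition state, which gives the trans ring fusion (5R, 10R) on the face dictated by the C3–C4 epoxide. The step needs opening at the fully substituted C4 and not at C3 (tertiary cation character, six- against five-membered ring) and ring closure faster than hydride-shift rearrangement of the epoxide (low temperature, a nucleophilic enol ether held in reach). The acidic work-up cleaves the remaining primary silyl ether of 5.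

Step 5
Reactants: 6 (4aR,5R,6S,8aR)-6-hydroxy-5-(hydroxymethyl)-5,8a-dimethyloctahydronaphthalen-2(1H)-one
Product: 7 (1S,2S,4aR,8aR)-2-hydroxy-1,4a-dimethyl-6-oxodecahydronaphthalene-1-carbaldehyde
Conditions: TEMPO (10 mol%), PhI(OAc)2 (1.1 equiv), CH2Cl2, rt
Reagents that add atoms: none
Why: Oxoammonium (TEMPO) oxidation takes primary alcohols much faster than secondary ones, so the C3 hydroxyl should remain; C4 has no hydrogen and cannot epimerize, and the neutral medium avoids retro-aldol opening of the β-hydroxy aldehyde.

Step 6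
Reactants: 7 (1S,2S,4aR,8aR)-2-hydroxy-1,4a-dimethyl-6-oxodecahydronaphthalene-1-carbaldehyde
Product: 9 (4aR,5S,6S,8aR)-5,6-dihydroxy-5,8a-dimethyloctahydronaphthalen-2(1H)-one, via formate 8 (not isolated)
Conditions: mCPBA (1.3 equiv), NaHCO3, CH2Cl2, 0 °C; then K2CO3 (cat.), MeOH, 0 °C
Reagents that add atoms: 3-chloroperbenzoic acid, OOC(=O)c1cccc(Cl)c1
Why: Baeyer–Villiger oxidation; in the peracid adduct of the aldehyde the fully substituted C4 should migrate to oxygen in preference to hydride, with retention of configuration, so the formyl carbon is exchanged for the equatorial C4 oxygen (4S); the ring ketone is expected to react much more slowly with buffered peracid at 0 °C, and the formate is removed by transesterification.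

Step 7
Reactants: 10 (2E)-2-methylbut-2-en-1-ol
Product: 11 [(2R,3R)-2,3-dimethyloxiran-2-yl]methanol
Conditions: Ti(OiPr)4 (10 mol%), D-(−)-diethyl tartrate (12 mol%), t-BuOOH (2 equiv), 4 Å molecular sieves, CH2Cl2, −20 °C
Reagents that add atoms: tert-butyl hydroperoxide, CC(C)(C)OO
Why: Sharpless asymmetric epoxidation with the tartrate enantiomeric to that of step 2, which should therefore give the (2R,3R)-epoxy alcohol; syn addition to the E-alkene keeps the two methyl groups cis.

Step 8
Reactants: 11 [(2R,3R)-2,3-dimethyloxiran-2-yl]methanol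
Product: 12 (2S,3R)-2,3-dimethyloxirane-2-carboxylic acid
Conditions: RuCl3·xH2O (2 mol%), NaIO4 (3 equiv), MeCN/EtOAc/H2O, 0 °C → rt
Reagents that add atoms: sodium periodate, [Na+].[O-]I(=O)(=O)=O (oxygen relayed through catalytic RuO4); water, O
Why: RuO4 oxidation of a primary alcohol to the acid through the aldehyde hydrate, a standard conversion of 2,3-epoxy alcohols to glycidic acids that leaves the epoxide intact; the descriptor at C2 changes from R to S only through the change in substituent priorities.

Step 9
Reactants: 9 (4aR,5S,6S,8aR)-5,6-dihydroxy-5,8a-dimethyloctahydronaphthalen-2(1H)-one, 12 (2S,3R)-2,3-dimethyloxirane-2-carboxylic acid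
Product: 14 (1S,2S,4aR,8aR)-1-hydroxy-1,4a-dimethyl-6-oxodecahydronaphthalen-2-yl (2S,3R)-2,3-dimethyloxirane-2-carboxylate, via mixed anhydride 13 (not isolated)
Conditions: 12, 2,4,6-trichlorobenzoyl chloride, Et3N, THF, 0 °C → rt; then 9, DMAP, toluene, rt
Reagents that add atoms: none
Why: Yamaguchi esterification; DMAP transfers the hindered acyl group from the mixed anhydride to the secondary equatorial C3 hydroxyl, while the tertiary C4 hydroxyl should not react under these conditions.

Step 10
Reactants: 14 (1S,2S,4aR,8aR)-1-hydroxy-1,4a-dimethyl-6-oxodecahydronaphthalen-2-yl (2S,3R)-2,3-dimethyloxirane-2-carboxylate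
Product: 15 (1S,2S,4aR,8aR)-1-(acetyloxy)-1,4a-dimethyl-6-oxodecahydronaphthalen-2-yl (2S,3R)-2,3-dimethyloxirane-2-carboxylate
Conditions: Ac2O (5 equiv), DMAP (1 equiv), Et3N, CH2Cl2, 40 °C
Reagents that add atoms: acetic anhydride, CC(=O)OC(C)=O
Why: DMAP-catalysed acylation of a tertiary alcohol through the N-acetylpyridinium ion; the C4 hydroxyl is equatorial and the only free hydroxyl in the molecule, and the absence of acid protects the epoxide.

Step 11
Reactants: 15 (1S,2S,4aR,8aR)-1-(acetyloxy)-1,4a-dimethyl-6-oxodecahydronaphthalen-2-yl (2S,3R)-2,3-dimethyloxirane-2-carboxylate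
Product: 16 (1S,2S,4aR,8aR)-1-(acetyloxy)-1,4a-dimethyl-6-oxo-7-(phenylselanyl)decahydronaphthalen-2-yl (2S,3R)-2,3-dimethyloxirane-2-carboxylate (either configuration at C7)
Conditions: LiN(SiMe3)2 (1.05 equiv), THF, −78 °C; PhSeBr, −78 °C
Reagents that add atoms: benzeneselenenyl bromide, Br[Se]c1ccccc1
Why: α-Selenenylation of a ketone lithium enolate; the silylamide base should deprotonate the ketone and not the less acidic acetate, and at C7 and not at C9, which is shielded by the quaternary C10; the new centre is removed in step 12.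

Step 12
Reactants: 16 (1S,2S,4aR,8aR)-1-(acetyloxy)-1,4a-dimethyl-6-oxo-7-(phenylselanyl)decahydronaphthalen-2-yl (2S,3R)-2,3-dimethyloxirane-2-carboxylate
Product: 19 (1S,2S,4aR,8aR)-1-(acetyloxy)-7-(2-hydroxypropan-2-yl)-1,4a-dimethyl-6-oxo-1,2,3,4,4a,5,6,8a-octahydronaphthalen-2-yl (2S,3R)-2,3-dimethyloxirane-2-carboxylate, via aldol adduct 17 (not isolated), via selenoxide 18 (not isolated)
Conditions: LiN(SiMe3)2 (1.1 equiv), THF, −78 °C; acetone (5 equiv); AcOH, −78 °C; then 30% H2O2, pyridine, CH2Cl2, 0 °C → rt
Reagents that add atoms: acetone, CC(C)=O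
Why: Aldol addition of the selenium-stabilized enolate (C7–H is the most acidic proton) to acetone, then oxidation to the selenoxide and syn-elimination; the elimination can only take a hydrogen from C6 because C11 carries none, so the C6=C7 enone with the free C11 hydroxyl should form regiospecifically under near-neutral conditions.

## Compound list

1 | (5E)-6,10-dimethylundeca-5,9-dien-2-one | CC(C)=CCC/C(C)=C/CCC(C)=O | starting material
2 | (5E,9E)-11-hydroxy-6,10-dimethylundeca-5,9-dien-2-one | OC/C(C)=C/CC/C(C)=C/CCC(C)=O | intermediate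
3 | (5E)-8-[(2S,3S)-3-(hydroxymethyl)-3-methyloxiran-2-yl]-6-methyloct-5-en-2-one | OC[C@]1(C)O[C@H]1CC/C(C)=C/CCC(C)=O | intermediate
4 | triethyl{[(2S,3S)-2-methyl-3-{(3E)-3-methyl-7-[(triethylsilyl)oxy]octa-3,7-dien-1-yl}oxiran-2-yl]methoxy}silane | CC[Si](CC)(CC)OC[C@]1(C)O[C@H]1CC/C(C)=C/CCC(=C)O[Si](CC)(CC)CC | intermediate
5 | (4aR,5R,6S,8aR)-6-hydroxy-5,8a-dimethyl-5-{[(triethylsilyl)oxy]methyl}octahydronaphthalen-2(1H)-one | CC[Si](CC)(CC)OC[C@]1(C)[C@@H](O)CC[C@]2(C)CC(=O)CC[C@H]21 | intermediate
6 | (4aR,5R,6S,8aR)-6-hydroxy-5-(hydroxymethyl)-5,8a-dimethyloctahydronaphthalen-2(1H)-one | OC[C@]1(C)[C@@H](O)CC[C@]2(C)CC(=O)CC[C@H]21 | intermediate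
7 | (1S,2S,4aR,8aR)-2-hydroxy-1,4a-dimethyl-6-oxodecahydronaphthalene-1-carbaldehyde | O=C[C@]1(C)[C@@H](O)CC[C@]2(C)CC(=O)CC[C@H]21 | intermediate
8 | (1S,2S,4aR,8aR)-2-hydroxy-1,4a-dimethyl-6-oxodecahydronaphthalen-1-yl formate | O=CO[C@]1(C)[C@@H](O)CC[C@]2(C)CC(=O)CC[C@H]21 | intermediate
9 | (4aR,5S,6S,8aR)-5,6-dihydroxy-5,8a-dimethyloctahydronaphthalen-2(1H)-one | O[C@]1(C)[C@@H](O)CC[C@]2(C)CC(=O)CC[C@H]21 | intermediate
10 | (2E)-2-methylbut-2-en-1-ol | C/C=C(\C)CO | starting material
11 | [(2R,3R)-2,3-dimethyloxiran-2-yl]methanol | OC[C@@]1(C)O[C@@H]1C | intermediate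
12 | (2S,3R)-2,3-dimethyloxirane-2-carboxylic acid | OC(=O)[C@@]1(C)O[C@@H]1C | intermediate
13 | (2S,3R)-2,3-dimethyloxirane-2-carboxylic 2,4,6-trichlorobenzoic anhydride | O=C(OC(=O)[C@@]1(C)O[C@@H]1C)c1c(Cl)cc(Cl)cc1Cl | intermediate
14 | (1S,2S,4aR,8aR)-1-hydroxy-1,4a-dimethyl-6-oxodecahydronaphthalen-2-yl (2S,3R)-2,3-dimethyloxirane-2-carboxylate | O[C@]1(C)[C@@H](OC(=O)[C@@]3(C)O[C@@H]3C)CC[C@]2(C)CC(=O)CC[C@H]21 | intermediate
15 | (1S,2S,4aR,8aR)-1-(acetyloxy)-1,4a-dimethyl-6-oxodecahydronaphthalen-2-yl (2S,3R)-2,3-dimethyloxirane-2-carboxylate | CC(=O)O[C@]1(C)[C@@H](OC(=O)[C@@]3(C)O[C@@H]3C)CC[C@]2(C)CC(=O)CC[C@H]21 | intermediate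
16 | (1S,2S,4aR,8aR)-1-(acetyloxy)-1,4a-dimethyl-6-oxo-7-(phenylselanyl)decahydronaphthalen-2-yl (2S,3R)-2,3-dimethyloxirane-2-carboxylate | CC(=O)O[C@]1(C)[C@@H](OC(=O)[C@@]3(C)O[C@@H]3C)CC[C@]2(C)CC(=O)C([Se]c4ccccc4)C[C@H]21 | intermediate
17 | (1S,2S,4aR,8aR)-1-(acetyloxy)-7-(2-hydroxypropan-2-yl)-1,4a-dimethyl-6-oxo-7-(phenylselanyl)decahydronaphthalen-2-yl (2S,3R)-2,3-dimethyloxirane-2-carboxylate | CC(=O)O[C@]1(C)[C@@H](OC(=O)[C@@]3(C)O[C@@H]3C)CC[C@]2(C)CC(=O)C([Se]c4ccccc4)(C(C)(C)O)C[C@H]21 | intermediate
18 | (1S,2S,4aR,8aR)-1-(acetyloxy)-7-(benzeneseleninyl)-7-(2-hydroxypropan-2-yl)-1,4a-dimethyl-6-oxodecahydronaphthalen-2-yl (2S,3R)-2,3-dimethyloxirane-2-carboxylate | CC(=O)O[C@]1(C)[C@@H](OC(=O)[C@@]3(C)O[C@@H]3C)CC[C@]2(C)CC(=O)C([Se](=O)c4ccccc4)(C(C)(C)O)C[C@H]21 | intermediate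
19 | (1S,2S,4aR,8aR)-1-(acetyloxy)-7-(2-hydroxypropan-2-yl)-1,4a-dimethyl-6-oxo-1,2,3,4,4a,5,6,8a-octahydronaphthalen-2-yl (2S,3R)-2,3-dimethyloxirane-2-carboxylate | CC(=O)O[C@]1(C)[C@@H](OC(=O)[C@@]2(C)O[C@@H]2C)CC[C@]2(C)CC(=O)C(C(C)(C)O)=C[C@H]21 | target

## Step count and least certain steps

Total: 12 steps. Longest linear sequence: 10 steps (steps 1–6 and 9–12); the acid 12 is made in the 2 steps 7 and 8.

Step 4 (key step). The oxygen-bearing CH2 group on the initiating carbon withdraws electron density, so ionization at C4 is slowed. The epoxide may then rearrange by hydride shift to a carbonyl compound or open at C3. The cation at C10 may also lose a proton before ring B closes, and the enol silyl ether may be cleaved by the Lewis acid before it can act. Fallback, setting out from 3 and coming back at 6: 3 would be silylated on the hydroxyl (Et3SiCl, imidazole) to (5E)-6-methyl-8-[(2S,3S)-3-methyl-3-{[(triethylsilyl)oxy]methyl}oxiran-2-yl]oct-5-en-2-one F1 and methylenated by a Wittig reaction (Ph3P=CH2) to triethyl({(2S,3S)-3-[(3E)-3,7-dimethylocta-3,7-dien-1-yl]-2-methyloxiran-2-yl}methoxy)silane F2. F2 would then be cyclized by the radical route, through titanocene-mediated reductive epoxide opening (Cp2TiCl made in the flask from Cp2TiCl2 and Mn dust, THF, rt). The tertiary C4 radical tolerates the neighbouring oxygen and closes both rings; the C4 configuration is then expected from the equatorial preference of the larger CH2OSiEt3 group. The product would be the exocyclic alkene (1R,2S,4aR,8aR)-1,4a-dimethyl-6-methylidene-1-{[(triethylsilyl)oxy]methyl}decahydronaphthalen-2-ol F3. Ozonolysis of F3 (O3, CH2Cl2, −78 °C; Me2S) should give 5, and the acid treatment of step 4 leads to 6.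

Step 6. Competing oxygen insertion into the ring B ketone (lactone formation), hydride instead of alkyl migration (acid formation), or retro-aldol opening of the β-hydroxy aldehyde may erode the step, because three carbonyl-derived pathways are open at once. Fallback, setting out from 6 and coming back at 9: the ring ketone of 6 would first be masked (ethylene glycol, pyridinium p-toluenesulfonate, benzene, reflux) as (4a'R,5'R,6'S,8a'R)-5'-(hydroxymethyl)-5',8a'-dimethyloctahydro-1'H-spiro[[1,3]dioxolane-2,2'-naphthalen]-6'-ol F4. The oxidation of step 5 would give (4a'R,5'S,6'S,8a'R)-6'-hydroxy-5',8a'-dimethyloctahydro-1'H-spiro[[1,3]dioxolane-2,2'-naphthalene]-5'-carbaldehyde F5. The Baeyer–Villiger oxidation would give (4a'R,5'S,6'S,8a'R)-6'-hydroxy-5',8a'-dimethyloctahydro-1'H-spiro[[1,3]dioxolane-2,2'-naphthalen]-5'-yl formate F6, and methanolysis would give (4a'R,5'S,6'S,8a'R)-5',8a'-dimethyloctahydro-1'H-spiro[[1,3]dioxolane-2,2'-naphthalene]-5',6'-diol F7. Aqueous acid (1 M HCl, THF) would return 9.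

Step 10. Acylation of a tertiary alcohol flanked by an ester and a quaternary centre may be very slow. Under forcing conditions the acyl groups may migrate between O3 and O4, or the ring ketone may be enol-acetylated. Fallback, setting out from 9 and coming back at 15: 9 would be acetylated on both hydroxyls before any epoxide is present, with a Lewis acid catalyst (Ac2O, Sc(OTf)3, MeCN, −20 °C), to (1S,2S,4aR,8aR)-1,4a-dimethyl-6-oxodecahydronaphthalene-1,2-diyl diacetate F8. The secondary acetate alone would be removed (K2CO3, MeOH, 0 °C) to give (1S,2S,4aR,8aR)-2-hydroxy-1,4a-dimethyl-6-oxodecahydronaphthalen-1-yl acetate F9. F9 would be esterified with 12 through 13 under the conditions of step 9 to give 15.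

Step 12. Addition of a fully substituted, selenium-bearing enolate to a ketone is reversible and crowded, so retro-aldol on warming or simple reprotonation to 16 may dominate. Fallback, setting out from 15 and coming back at 19: the unsubstituted enolate of 15 (LiN(SiMe3)2, THF, −78 °C) would be added to acetone to give (1S,2S,4aR,8aR)-1-(acetyloxy)-7-(2-hydroxypropan-2-yl)-1,4a-dimethyl-6-oxodecahydronaphthalen-2-yl (2S,3R)-2,3-dimethyloxirane-2-carboxylate F10. Dehydration (Burgess reagent, then DBU) would give the conjugated (1S,2S,4aR,8aR)-1-(acetyloxy)-1,4a-dimethyl-6-oxo-7-(propan-2-ylidene)decahydronaphthalen-2-yl (2S,3R)-2,3-dimethyloxirane-2-carboxylate F11. A singlet-oxygen ene reaction (O2, tetraphenylporphyrin, light, CH2Cl2, 0 °C) should abstract hydrogen from C6, the position geminal to the carbonyl-bearing carbon, and place oxygen on C11. This would give (1S,2S,4aR,8aR)-1-(acetyloxy)-7-(2-hydroperoxypropan-2-yl)-1,4a-dimethyl-6-oxo-1,2,3,4,4a,5,6,8a-octahydronaphthalen-2-yl (2S,3R)-2,3-dimethyloxirane-2-carboxylate F12, which PPh3 would reduce in the same flask to 19.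

## Further compounds

F1 | step 4 | (5E)-6-methyl-8-[(2S,3S)-3-methyl-3-{[(triethylsilyl)oxy]methyl}oxiran-2-yl]oct-5-en-2-one | CC[Si](CC)(CC)OC[C@]1(C)O[C@H]1CC/C(C)=C/CCC(C)=O
F2 | step 4 | triethyl({(2S,3S)-3-[(3E)-3,7-dimethylocta-3,7-dien-1-yl]-2-methyloxiran-2-yl}methoxy)silane | CC[Si](CC)(CC)OC[C@]1(C)O[C@H]1CC/C(C)=C/CCC(C)=C
F3 | step 4 | (1R,2S,4aR,8aR)-1,4a-dimethyl-6-methylidene-1-{[(triethylsilyl)oxy]methyl}decahydronaphthalen-2-ol | CC[Si](CC)(CC)OC[C@]1(C)[C@@H](O)CC[C@]2(C)CC(=C)CC[C@H]21
F4 | step 6 | (4a'R,5'R,6'S,8a'R)-5'-(hydroxymethyl)-5',8a'-dimethyloctahydro-1'H-spiro[[1,3]dioxolane-2,2'-naphthalen]-6'-ol | OC[C@]1(C)[C@@H](O)CC[C@]2(C)CC3(OCCO3)CC[C@H]21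
F5 | step 6 | (4a'R,5'S,6'S,8a'R)-6'-hydroxy-5',8a'-dimethyloctahydro-1'H-spiro[[1,3]dioxolane-2,2'-naphthalene]-5'-carbaldehyde | O=C[C@]1(C)[C@@H](O)CC[C@]2(C)CC3(OCCO3)CC[C@H]21
F6 | step 6 | (4a'R,5'S,6'S,8a'R)-6'-hydroxy-5',8a'-dimethyloctahydro-1'H-spiro[[1,3]dioxolane-2,2'-naphthalen]-5'-yl formate | O=CO[C@]1(C)[C@@H](O)CC[C@]2(C)CC3(OCCO3)CC[C@H]21
F7 | step 6 | (4a'R,5'S,6'S,8a'R)-5',8a'-dimethyloctahydro-1'H-spiro[[1,3]dioxolane-2,2'-naphthalene]-5',6'-diol | O[C@]1(C)[C@@H](O)CC[C@]2(C)CC3(OCCO3)CC[C@H]21
F8 | step 10 | (1S,2S,4aR,8aR)-1,4a-dimethyl-6-oxodecahydronaphthalene-1,2-diyl diacetate | CC(=O)O[C@]1(C)[C@@H](OC(C)=O)CC[C@]2(C)CC(=O)CC[C@H]21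
F9 | step 10 | (1S,2S,4aR,8aR)-2-hydroxy-1,4a-dimethyl-6-oxodecahydronaphthalen-1-yl acetate | CC(=O)O[C@]1(C)[C@@H](O)CC[C@]2(C)CC(=O)CC[C@H]21
F10 | step 12 | (1S,2S,4aR,8aR)-1-(acetyloxy)-7-(2-hydroxypropan-2-yl)-1,4a-dimethyl-6-oxodecahydronaphthalen-2-yl (2S,3R)-2,3-dimethyloxirane-2-carboxylate | CC(=O)O[C@]1(C)[C@@H](OC(=O)[C@@]3(C)O[C@@H]3C)CC[C@]2(C)CC(=O)C(C(C)(C)O)C[C@H]21
F11 | step 12 | (1S,2S,4aR,8aR)-1-(acetyloxy)-1,4a-dimethyl-6-oxo-7-(propan-2-ylidene)decahydronaphthalen-2-yl (2S,3R)-2,3-dimethyloxirane-2-carboxylate | CC(=O)O[C@]1(C)[C@@H](OC(=O)[C@@]3(C)O[C@@H]3C)CC[C@]2(C)CC(=O)C(=C(C)C)C[C@H]21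
F12 | step 12 | (1S,2S,4aR,8aR)-1-(acetyloxy)-7-(2-hydroperoxypropan-2-yl)-1,4a-dimethyl-6-oxo-1,2,3,4,4a,5,6,8a-octahydronaphthalen-2-yl (2S,3R)-2,3-dimethyloxirane-2-carboxylate | CC(=O)O[C@]1(C)[C@@H](OC(=O)[C@@]3(C)O[C@@H]3C)CC[C@]2(C)CC(=O)C(C(C)(C)OO)=C[C@H]21
A1 | alternative 1 | (4aR)-6-{[tert-butyl(dimethyl)silyl]oxy}-1,4a-dimethyl-4,4a,5,6,7,8-hexahydronaphthalen-2(3H)-one | O=C1CC[C@]2(C)CC(O[Si](C)(C)C(C)(C)C)CCC2=C1C
A2 | alternative 2 | (6S)-6-(benzyloxy)-3-methylcyclohex-2-en-1-one | CC1=CC(=O)[C@@H](OCc2ccccc2)CC1
A3 | alternative 2 | (2S,4aR,8aS)-2-(benzyloxy)-4a-methyl-2,3,4,4a,5,8a-hexahydronaphthalene-1,6-dione | O=C1[C@@H](OCc3ccccc3)CC[C@]2(C)CC(=O)C=C[C@@H]21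
A4 | alternative 3 | (3S,1(10)E,4E)-3-(benzyloxy)germacra-1(10),4,7(11)-trien-8-one | C/C1=C\C[C@H](OCc2ccccc2)/C(C)=C/CC(=C(C)C)C(=O)C1
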